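**Assumption:** atom labels C1–C20 are the labdane numbering of the target and are used for every intermediate (α/β as in the usual labdane drawing, C20 on C10 = β). The target is (13R)-20-acetoxy-9α,13-epoxylabdane-19,6β:15,16-diolide (4S,5R,6R,8R,9R,10S,13R). Commercial but-3-enylmagnesium bromide solution is taken as a starting material.

## Retrosynthetic overview

1. Target ⇒ spiro-butanolide 20 (C20 CO2allyl → CH2OAc at the end); 20 ⇒ desymmetrising Baeyer–Villiger ring expansion of prochiral spirocyclobutanone 19 (butanolide ring and C13 made last).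
2. 19 ⇒ dichloroketene [2+2] and dechlorination of exocyclic enol ether 15 ⇒ iodoetherification/elimination of carbinol 13 ⇒ butenyl addition to C9 ketone 11 (spiro-oxolane, C9).
3. 11 ⇒ ring A by C10 alkylation with 1,3-diiodopropane, then lactone-enolate C3–C4 closure of bicyclic β-keto ester 8 (C10, C4).
4. 8 ⇒ ring B by vinylogous Mukaiyama–Michael addition of silyloxyfuran 6 to enone 4 (C6–C7, sets C6), then intramolecular Michael addition (C5–C10).
5. Ring order: 19,6-lactone (from butenolide 5) → ring B → ring A → oxolane → cyclobutanone → butanolide.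

## Route

Step 1
Reactants: 1 allyl acetate; 2 methacryloyl chloride
Product: 4 allyl 4-methyl-3-oxopent-4-enoate, via lithium enolate 3 (not isolated)
Conditions: LDA (2.1 equiv), THF, −78 °C; then 2 (1.0 equiv), −78 °C; 1 M HCl quench; used fresh (BHT)
Reagents that add atoms: none
Why: crossed Claisen condensation, in which the lithium ester enolate is C-acylated by the acid chloride at −78 °C and the second equivalent of base stores the β-keto ester as its enolate, which prevents over-acylation (no stereocentre).

Step 2
Reactants: 5 3-methyl-2(5H)-furanone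
Product: 6 3-methyl-2-(trimethylsilyloxy)furan
Conditions: TMSOTf (1.1 equiv), Et3N (1.3 equiv), Et2O, 0 °C; filtration, distillation
Reagents that add atoms: trimethylsilyl trifluoromethanesulfonate, C[Si](C)(C)OS(=O)(=O)C(F)(F)F
Why: soft enolisation and O-silylation of the butenolide give the aromatic silyl dienol ether (silyloxyfuran formation).

Step 3
Reactants: 4 allyl 4-methyl-3-oxopent-4-enoate; 6 3-methyl-2-(trimethylsilyloxy)furan
Product: 8 allyl (3aS,7aR)-3,6-dimethyl-2,5-dioxooctahydro-1-benzofuran-4-carboxylate (ring B fused cis to the lactone; C4/C8/C10 labile), via butenolide adduct 7 (not isolated)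
Conditions: Cu(OTf)2 (10 mol %), t-Bu-bis(oxazoline) (11 mol %, the antipode that gives 6R), (CF3)2CHOH (1.2 equiv), CH2Cl2, −78 °C; then i-Pr2NEt (0.5 equiv), −20 °C → rt
Reagents that add atoms: none
Why: chelation of the 1,3-dicarbonyl unit of 4 to the chiral Cu(II) Lewis acid activates the enone for an enantioselective vinylogous Mukaiyama–Michael addition of the furan γ-carbon (C6–C7 bond, C6 set as R by the catalyst), and the amine then triggers a 6-exo intramolecular Michael addition of the β-keto ester to the butenolide, whose four-atom tether allows only the cis ring fusion at C5.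

Step 4
Reactants: 8 bicyclic β-keto ester; 9 1,3-diiodopropane
Product: 10 allyl (3aS,4R,7aR)-4-(3-iodopropyl)-3,6-dimethyl-2,5-dioxooctahydro-1-benzofuran-4-carboxylate (C4/C8 epimers)
Conditions: 9 (3 equiv), Cs2CO3 (1.2 equiv), MeCN, 0 °C → rt
Reagents that add atoms: none
Why: C-alkylation of the cyclic β-keto ester enolate takes place on the convex face of the cis-fused bicycle, anti to C4 on the neighbouring carbon, which sets C10 (chain α, ester β).

Step 5
Reactants: 10 iodide
Product: 11 allyl 9-oxo-11,12,13,14,15,16-hexanorlabdan-19,6β-olid-20-oate (5α-H,8α-Me; trans-decalin)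
Conditions: LiHMDS (2.3 equiv), THF, −78 → 0 °C; then t-BuOH (5 equiv), rt, 2 h; 1 M HCl
Reagents that add atoms: none
Why: intramolecular 6-exo-tet alkylation of the lactone enolate closes ring A, and because the tether on C10 can reach only the enolate face syn to C10 the new quaternary C4 carries C19 β and methyl α (trans-decalin), while the t-BuOH/LiOt-Bu quench equilibrates C8 to the equatorial 8α-methyl epimer.

Step 6
Reactants: 11 tricyclic ketone; 12 but-3-enylmagnesium bromide
Product: 13 allyl 9α-hydroxy-14,15-dinorlabd-13(16)-en-19,6β-olid-20-oate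
Conditions: 12 (3 equiv), LaCl3·2LiCl (1.1 equiv), THF, −78 → −20 °C; 1 M HCl, 0 °C
Reagents that add atoms: none
Why: lanthanide-promoted Grignard 1,2-addition to the hindered, enolisable ketone (esters untouched at low temperature), with the bulky reagent entering equatorially from the β side because the axial path is blocked by H5α/H7α, as alkyl-metal reagents do with the 20-methyl 9-oxo-19,6β-olide of this series, which sets C9 (9α-OH).

Step 7
Reactants: 13 alkenol
Product: 14 allyl 9α,13-epoxy-16-iodo-14,15-dinorlabdan-19,6β-olid-20-oate (C13 epimers)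
Conditions: I2 (1.5 equiv), NaHCO3 (3 equiv), MeCN, 0 °C, dark
Reagents that add atoms: iodine, II
Why: 5-exo iodoetherification of the tertiary alcohol onto the terminal alkene forms the spiro-oxolane (the transient C13 centre is removed in step 8).

Step 8
Reactants: 14 iodoether
Product: 15 allyl 9α,13-epoxy-14,15-dinorlabd-13(16)-en-19,6β-olid-20-oate
Conditions: KOt-Bu (1.5 equiv), THF, 0 °C; used crude
Reagents that add atoms: none
Why: E2 dehydroiodination of the β-branched primary iodide can only remove H13 and gives the exocyclic enol ether.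

Step 9
Reactants: 15 enol ether; 16 dichloroacetyl chloride
Product: 18 allyl 14,14-dichloro-9α,13-epoxy-15-oxo-15,16-cyclolabdan-19,6β-olid-20-oate (C13 epimers), via dichloroketene 17 (not isolated)
Conditions: 16 (2 equiv, slow addition), Et3N (2.2 equiv), Et2O/hexane, 0 °C → rt
Reagents that add atoms: none
Why: ketene–enol ether [2+2] cycloaddition with the usual regiochemistry (carbonyl carbon to the CH2 terminus, CCl2 to the oxygenated C13); the facial selectivity does not matter because C13 becomes prochiral in step 10.

Step 10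
Reactants: 18 dichlorocyclobutanone
Product: 19 allyl 9α,13-epoxy-15-oxo-15,16-cyclolabdan-19,6β-olid-20-oate (prochiral spirocyclobutanone)
Conditions: Zn dust (6 equiv), AcOH, rt
Reagents that add atoms: none
Why: zinc reductive dechlorination of the α,α-dichloroketone, the standard route to 3-alkoxycyclobutanones, leaves two constitutionally identical CH2 arms on C13.

Step 11
Reactants: 19 spirocyclobutanone
Product: 20 allyl (13R)-9α,13-epoxylabdane-19,6β:15,16-diolid-20-oate
Conditions: H8-TRIP chiral phosphoric acid (10 mol %), 30 % aq H2O2 (1.5 equiv), CHCl3, −40 °C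
Reagents that add atoms: hydrogen peroxide, OO
Why: Proposed new method: catalyst-controlled desymmetrising Baeyer–Villiger ring expansion of a prochiral 3-alkoxy-3-alkyl spirocyclobutanone set in a chiral polycycle; the acid adds H2O2 to the strained ketone and the Criegee adduct forms with its OH syn to the oxolane oxygen (O–H···O contact, so the two ketone faces are no longer equivalent), the chiral phosphate then clamps OH and OOH by two hydrogen bonds and holds the O–O bond antiperiplanar to only one CH2–C15 bond, and strain release drives the 1,2-shift of that CH2 to oxygen (the arm on the C8 side gives 13R; the catalyst antipode is fixed in one screening run because the remote substrate chirality gives almost no bias); the closest known reaction is the chiral phosphoric acid/H2O2 or Sc(III)–N,N′-dioxide/peracid asymmetric Baeyer–Villiger oxidation of 3-monosubstituted prochiral cyclobutanones.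

Step 12
Reactants: 20 allyl ester
Product: 21 (13R)-9α,13-epoxylabdane-19,6β:15,16-diolid-20-oic acid
Conditions: Pd(PPh3)4 (5 mol %), morpholine (2 equiv), THF, 0 °C → rt; 1 M HCl work-up
Reagents that add atoms: none
Why: Tsuji–Trost deallylation through a π-allyl palladium complex trapped by the amine frees the hindered acid under neutral conditions that leave both lactones and the β-alkoxy lactone untouched.

Step 13
Reactants: 21 acid
Product: 22 (13R)-9α,13-epoxy-20-hydroxylabdane-19,6β:15,16-diolide
Conditions: BH3·SMe2 (2 equiv), THF, 0 °C → rt; then H2O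
Reagents that add atoms: none
Why: borane reduces a carboxylic acid through its acyloxyborane much faster than it reduces γ-lactones (chemoselective borane reduction).

Step 14
Reactants: 22 alcohol; 23 acetic anhydride
Product: 24 (13R)-20-acetoxy-9α,13-epoxylabdane-19,6β:15,16-diolide (target)
Conditions: 23 (3 equiv), pyridine, DMAP (10 mol %), CH2Cl2, rt
Reagents that add atoms: none
Why: DMAP-catalysed acyl transfer acetylates the neopentyl primary alcohol, the only free hydroxyl.

## Compound list

1 | allyl acetate | CC(=O)OCC=C | starting material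
2 | methacryloyl chloride | CC(=C)C(=O)Cl | starting material
3 | lithium 1-(allyloxy)ethenolate (enolate of 1) | [Li+].[O-]C(=C)OCC=C | intermediate
4 | allyl 4-methyl-3-oxopent-4-enoate | C=C(C)C(=O)CC(=O)OCC=C | intermediate
5 | 3-methyl-2(5H)-furanone | CC1=CCOC1=O | starting material
6 | 3-methyl-2-(trimethylsilyloxy)furan | CC1=C(O[Si](C)(C)C)OC=C1 | intermediate
7 | allyl 4-methyl-5-[(2R)-4-methyl-5-oxo-2,5-dihydrofuran-2-yl]-3-oxopentanoate (C8 epimers) | C=CCOC(=O)CC(=O)C(C)C[C@H]1OC(=O)C(C)=C1 | intermediate
8 | allyl (3aS,7aR)-3,6-dimethyl-2,5-dioxooctahydro-1-benzofuran-4-carboxylate (H5/H6 cis; C4, C8, C10 labile) | C=CCOC(=O)C1C(=O)C(C)C[C@H]2OC(=O)C(C)[C@@H]12 | intermediate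
9 | 1,3-diiodopropane | ICCCI | starting material
10 | allyl (3aS,4R,7aR)-4-(3-iodopropyl)-3,6-dimethyl-2,5-dioxooctahydro-1-benzofuran-4-carboxylate (chain trans to C4; C4, C8 epimers) | C=CCOC(=O)[C@@]1(CCCI)C(=O)C(C)C[C@H]2OC(=O)C(C)[C@@H]12 | intermediate
11 | allyl 9-oxo-11,12,13,14,15,16-hexanorlabdan-19,6β-olid-20-oate (4α-Me, 5α-H, 8α-Me, 10β-CO2allyl) | C=CCOC(=O)[C@@]12CCC[C@]3(C)C(=O)O[C@H](C[C@@H](C)C1=O)[C@H]23 | intermediate
12 | but-3-enylmagnesium bromide | C=CCC[Mg]Br | starting material
13 | allyl 9α-hydroxy-14,15-dinorlabd-13(16)-en-19,6β-olid-20-oate | C=CCOC(=O)[C@@]12CCC[C@]3(C)C(=O)O[C@H](C[C@@H](C)[C@]1(O)CCC=C)[C@H]23 | intermediate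
14 | allyl 9α,13-epoxy-16-iodo-14,15-dinorlabdan-19,6β-olid-20-oate (C13 epimers) | C=CCOC(=O)[C@@]12CCC[C@]3(C)C(=O)O[C@H](C[C@@H](C)[C@]14CCC(CI)O4)[C@H]23 | intermediate
15 | allyl 9α,13-epoxy-14,15-dinorlabd-13(16)-en-19,6β-olid-20-oate | C=CCOC(=O)[C@@]12CCC[C@]3(C)C(=O)O[C@H](C[C@@H](C)[C@]14CCC(=C)O4)[C@H]23 | intermediate
16 | dichloroacetyl chloride | O=C(Cl)C(Cl)Cl | starting material
17 | dichloroketene | ClC(Cl)=C=O | intermediate
18 | allyl 14,14-dichloro-9α,13-epoxy-15-oxo-15,16-cyclolabdan-19,6β-olid-20-oate (C13 epimers) | C=CCOC(=O)[C@@]12CCC[C@]3(C)C(=O)O[C@H](C[C@@H](C)[C@]14CCC5(CC(=O)C5(Cl)Cl)O4)[C@H]23 | intermediate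
19 | allyl 9α,13-epoxy-15-oxo-15,16-cyclolabdan-19,6β-olid-20-oate (C13 prochiral) | C=CCOC(=O)[C@@]12CCC[C@]3(C)C(=O)O[C@H](C[C@@H](C)[C@]14CCC5(CC(=O)C5)O4)[C@H]23 | intermediate
20 | allyl (13R)-9α,13-epoxylabdane-19,6β:15,16-diolid-20-oate | C=CCOC(=O)[C@@]12CCC[C@]3(C)C(=O)O[C@H](C[C@@H](C)[C@]14CC[C@@]1(COC(=O)C1)O4)[C@H]23 | intermediate
21 | (13R)-9α,13-epoxylabdane-19,6β:15,16-diolid-20-oic acid | OC(=O)[C@@]12CCC[C@]3(C)C(=O)O[C@H](C[C@@H](C)[C@]14CC[C@@]1(COC(=O)C1)O4)[C@H]23 | intermediate
22 | (13R)-9α,13-epoxy-20-hydroxylabdane-19,6β:15,16-diolide | OC[C@@]12CCC[C@]3(C)C(=O)O[C@H](C[C@@H](C)[C@]14CC[C@@]1(COC(=O)C1)O4)[C@H]23 | intermediate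
23 | acetic anhydride | CC(=O)OC(C)=O | starting material
24 | (13R)-20-acetoxy-9α,13-epoxylabdane-19,6β:15,16-diolide | CC(=O)OC[C@@]12CCC[C@]3(C)C(=O)O[C@H](C[C@@H](C)[C@]14CC[C@@]1(COC(=O)C1)O4)[C@H]23 | target

## Step count and risks

Total steps: 14. Longest linear sequence: 13 (steps 1, 3–14; step 2 is the side branch).

**Step 11 (proposed new step).** The catalyst may fail to tell the two CH2 arms apart and give a C13 mixture. The fallback uses known chemistry, sets out from 18 and comes back at 20. The C13 epimers of 18 are oxidised directly with mCPBA/NaHCO3 in CH2Cl2. In α,α-dichlorocyclobutanones only the CH2 carbon migrates, so oxygen enters between C15 and C16 and the C13 configuration is the one fixed by the [2+2] step. This gives allyl 14,14-dichloro-9α,13-epoxylabdane-19,6β:15,16-diolid-20-oate F4, whose epimer with the spatial arrangement of 20 is separated by chromatography. Zn/AcOH dechlorination of F4 then gives 20. The facial selectivity of the [2+2] is not predictable here, so this fallback may cost up to half the material.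

**Step 5.** The ketone enolate formed alongside the lactone enolate may O-alkylate (six-membered enol ether) instead of the lactone enolate closing ring A. The fallback sets out from 10 and comes back at 11. TMSOTf/Et3N first converts the C9 ketone into the trimethylsilyl enol ether of 10 F1, so that one equivalent of LDA can form only the lactone enolate. The 6-exo-tet closure then gives the tricyclic silyl enol ether F2. Hydrolysis with 1 M HCl in THF returns 11 with C8 under thermodynamic control.

**Step 6.** Chelation of the metal between the C9 ketone and the axial C20 ester could turn the attack to the α face and give the 9β-alcohol. The fallback sets out from 11 and comes back at 13. Dimethylsulfoxonium methylide (Me3S(O)I, NaH, DMSO) transfers CH2 under reversible-betaine control into the equatorial position and gives the 9α,11-epoxide F3 (oxygen axial, α). Copper(I)-catalysed opening at the CH2 terminus with allylmagnesium chloride (THF, −30 °C) then gives 13.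

Further compounds
F1 | step 5 | trimethylsilyl enol ether of 10 (C8=C9–OTMS) | C=CCOC(=O)[C@@]1(CCCI)C(O[Si](C)(C)C)=C(C)C[C@H]2OC(=O)C(C)[C@@H]12
F2 | step 5 | allyl 9-(trimethylsilyloxy)-11,12,13,14,15,16-hexanorlabd-8-en-19,6β-olid-20-oate | C=CCOC(=O)[C@@]12CCC[C@]3(C)C(=O)O[C@H](CC(C)=C1O[Si](C)(C)C)[C@H]23
F3 | step 6 | allyl 9α,11-epoxy-12,13,14,15,16-pentanorlabdan-19,6β-olid-20-oate | C=CCOC(=O)[C@@]12CCC[C@]3(C)C(=O)O[C@H](C[C@@H](C)[C@]14CO4)[C@H]23
F4 | step 11 | allyl 14,14-dichloro-9α,13-epoxylabdane-19,6β:15,16-diolid-20-oate (C13 arranged as in 20; 13S by CIP) | C=CCOC(=O)[C@@]12CCC[C@]3(C)C(=O)O[C@H](C[C@@H](C)[C@]14CC[C@@]1(COC(=O)C1(Cl)Cl)O4)[C@H]23
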